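**Strategy.** Ring C of the flavonol is opened at O1–C2 and then cut on both sides of C4, the carbonyl carbon bonded only to C4a of ring A and to the oxygen-bearing C3. Because C4 carries nothing else, it can be supplied as carbon monoxide. One palladium-catalysed carbonylative α-arylation joins a ring A aryl iodide, CO and a ring B α-alkoxy ketone, forming C4a–C4 and C4–C3 together and giving the 1,3-diketone with the C3 oxygen in place. The iodide carries the C8 prenyl group, a MOM ether on the future O1 and a methyl ether on O5, so only one phenol can close ring C. The ketone carries O3 and O4' as MOM ethers.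

Key step: step 5

Remark: the target has no stereocentre; MOM = methoxymethyl. O3 is carried as a MOM ether rather than a methyl ether, so the only ether left to cleave at the end is the chelated O5 methyl ether. Compound 8 is taken as purchasable.

**Step 1**
Reactants: 1 3,5-dimethoxyphenol
Product: 2 1,3-dimethoxy-5-(methoxymethoxy)benzene
Conditions: MOMCl, iPr2NEt, CH2Cl2, 0 °C → rt
Reagents that add atoms: chloromethyl methyl ether (MOMCl), COCCl
Why: O-alkylation of the single phenol by the reactive α-chloro ether under amine base (acetal protection) should be clean and installs the group that directs both later metalations.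

**Step 2**
Reactants: 2 1,3-dimethoxy-5-(methoxymethoxy)benzene; 3 1-bromo-3-methylbut-2-ene (prenyl bromide)
Product: 5 1,5-dimethoxy-3-(methoxymethoxy)-2-(3-methylbut-2-enyl)benzene, via aryllithium 4 (not isolated)
Conditions: n-BuLi, THF, 0 °C; then 3, −78 °C → rt
Reagents that add atoms: none
Why: Directed ortho-metalation should place lithium on one of the two equivalent carbons flanked by OMOM and OMe (the stronger acetal director outweighs the position between the two methoxy groups), and the aryllithium should be alkylated at the primary carbon of the allylic bromide (SN2).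

**Step 3**
Reactants: 5 1,5-dimethoxy-3-(methoxymethoxy)-2-(3-methylbut-2-enyl)benzene
Product: 7 2-iodo-1,5-dimethoxy-3-(methoxymethoxy)-4-(3-methylbut-2-enyl)benzene, via aryllithium 6 (not isolated)
Conditions: n-BuLi, THF, −10 °C; then I2, THF, −78 °C; aq. Na2S2O3
Reagents that add atoms: iodine, II
Why: A second directed ortho-metalation should occur at the only remaining carbon flanked by OMOM and OMe, with pre-coordination to the acetal favouring ring over benzylic deprotonation, and iodinolysis of the aryllithium at low temperature should leave the alkene untouched.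

**Step 4**
Reactants: 8 2-hydroxy-1-(4-hydroxyphenyl)ethanone
Product: 9 2-(methoxymethoxy)-1-[4-(methoxymethoxy)phenyl]ethanone
Conditions: MOMCl (3 equiv), iPr2NEt, CH2Cl2, 0 °C → rt
Reagents that add atoms: chloromethyl methyl ether (MOMCl), COCCl
Why: Double O-alkylation of the phenol and the primary ketol hydroxyl with MOMCl under a hindered amine base (acetal protection) should give a ketone with one enolisable position whose α-oxygen can chelate magnesium.

**Step 5**
Reactants: 7 2-iodo-1,5-dimethoxy-3-(methoxymethoxy)-4-(3-methylbut-2-enyl)benzene; 9 2-(methoxymethoxy)-1-[4-(methoxymethoxy)phenyl]ethanone; 10 carbon monoxide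
Product: 11 1-[4,6-dimethoxy-2-(methoxymethoxy)-3-(3-methylbut-2-enyl)phenyl]-2-(methoxymethoxy)-3-[4-(methoxymethoxy)phenyl]propane-1,3-dione (racemic at C2, enolisable)
Conditions: Pd(dba)2 (5 mol %), Xantphos (5 mol %), MgCl2, Et3N, CO (3 bar), 9 (2 equiv), dioxane, 80 °C; aq. NH4Cl
Reagents that add atoms: none
Why: Oxidative addition of the C–I bond of 7 to zerovalent palladium gives an arylpalladium iodide (divalent palladium), CO inserts to the aroylpalladium species, and the magnesium enolate of 9, formed by soft enolisation with MgCl2/Et3N and held as a five-membered chelate through the α-OMOM oxygen, displaces iodide before reductive elimination forms the C–C bond, the product being trapped as its magnesium diketonate. The closest known reaction type is the palladium-catalysed carbonylative α-arylation of ketones with aryl iodides to 1,3-diketones. No ring is closed; the one new stereocentre (C2 of the diketone) should form racemic, is enolisable and is erased in step 6. The step needs CO insertion before C–C coupling and acylation at carbon rather than oxygen: the two ortho alkoxy groups and the CO pressure should favour migratory insertion over direct arylation, the chelated magnesium enolate should react at carbon, and the more acidic product is sequestered as a chelate and should not be acylated again. The prenyl alkene (meta to the iodide, out of reach of the acylpalladium centre) and the MOM acetals should be inert to these mildly basic conditions.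

**Step 6**
Reactants: 11 1-[4,6-dimethoxy-2-(methoxymethoxy)-3-(3-methylbut-2-enyl)phenyl]-2-(methoxymethoxy)-3-[4-(methoxymethoxy)phenyl]propane-1,3-dione
Product: 13 3-hydroxy-2-(4-hydroxyphenyl)-5,7-dimethoxy-8-(3-methylbut-2-enyl)chromen-4-one, via triol diketone 12 (not isolated)
Conditions: 3 M aq. HCl/MeOH (1:5), 50 °C
Reagents that add atoms: none
Why: Acid-catalysed acetal methanolysis should remove all three MOM groups, and the single freed ring A phenol should add to the ring B carbonyl and dehydrate (cyclodehydration of an o-hydroxyaryl 1,3-diketone) to the 3-hydroxyflavone, the O5 methyl ether ensuring that only O1 can close ring C and the dilute acid sparing the prenyl group.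

**Step 7**
Reactants: 13 3-hydroxy-2-(4-hydroxyphenyl)-5,7-dimethoxy-8-(3-methylbut-2-enyl)chromen-4-one
Product: 14 isoanhydroicaritin, 3,5-dihydroxy-2-(4-hydroxyphenyl)-7-methoxy-8-(3-methylbut-2-enyl)chromen-4-one
Conditions: MgI2·OEt2 (4 equiv), THF, 60 °C; then aq. NH4Cl
Reagents that add atoms: none
Why: Chelation-assisted ether cleavage: magnesium should bridge the C4 carbonyl and the O5 methyl ether in a six-membered chelate while iodide removes the methyl group by SN2 attack, whereas the O7 methyl ether has no neighbouring carbonyl and the prenyl group sees no protic acid.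

**Compound list**
1 | 3,5-dimethoxyphenol | COc1cc(O)cc(OC)c1 | starting material
2 | 1,3-dimethoxy-5-(methoxymethoxy)benzene | COCOc1cc(OC)cc(OC)c1 | intermediate
3 | 1-bromo-3-methylbut-2-ene (prenyl bromide) | CC(C)=CCBr | starting material
4 | [2,4-dimethoxy-6-(methoxymethoxy)phenyl]lithium | [Li]c1c(OC)cc(OC)cc1OCOC | intermediate (not isolated)
5 | 1,5-dimethoxy-3-(methoxymethoxy)-2-(3-methylbut-2-enyl)benzene | COc1cc(OC)cc(OCOC)c1CC=C(C)C | intermediate
6 | [4,6-dimethoxy-2-(methoxymethoxy)-3-(3-methylbut-2-enyl)phenyl]lithium | [Li]c1c(OC)cc(OC)c(CC=C(C)C)c1OCOC | intermediate (not isolated)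
7 | 2-iodo-1,5-dimethoxy-3-(methoxymethoxy)-4-(3-methylbut-2-enyl)benzene | COc1cc(OC)c(I)c(OCOC)c1CC=C(C)C | intermediate
8 | 2-hydroxy-1-(4-hydroxyphenyl)ethanone | O=C(CO)c1ccc(O)cc1 | starting material
9 | 2-(methoxymethoxy)-1-[4-(methoxymethoxy)phenyl]ethanone | COCOCC(=O)c1ccc(OCOC)cc1 | intermediate
10 | carbon monoxide | [C-]#[O+] | starting material
11 | 1-[4,6-dimethoxy-2-(methoxymethoxy)-3-(3-methylbut-2-enyl)phenyl]-2-(methoxymethoxy)-3-[4-(methoxymethoxy)phenyl]propane-1,3-dione (racemic) | COCOC(C(=O)c1ccc(OCOC)cc1)C(=O)c1c(OC)cc(OC)c(CC=C(C)C)c1OCOC | intermediate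
12 | 2-hydroxy-1-[2-hydroxy-4,6-dimethoxy-3-(3-methylbut-2-enyl)phenyl]-3-(4-hydroxyphenyl)propane-1,3-dione (racemic) | COc1cc(OC)c(C(=O)C(O)C(=O)c2ccc(O)cc2)c(O)c1CC=C(C)C | intermediate (not isolated)
13 | 3-hydroxy-2-(4-hydroxyphenyl)-5,7-dimethoxy-8-(3-methylbut-2-enyl)chromen-4-one | COc1cc(OC)c2c(=O)c(O)c(-c3ccc(O)cc3)oc2c1CC=C(C)C | intermediate
14 | isoanhydroicaritin, 3,5-dihydroxy-2-(4-hydroxyphenyl)-7-methoxy-8-(3-methylbut-2-enyl)chromen-4-one | COc1cc(O)c2c(=O)c(O)c(-c3ccc(O)cc3)oc2c1CC=C(C)C | target

**Total steps:** 7. **Longest linear sequence:** 6 steps (steps 1, 2, 3, 5, 6 and 7 from 3,5-dimethoxyphenol 1); the ring B branch adds step 4.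

**Steps most likely to fail**

Step 5. Oxidative addition and acyl transfer at the doubly ortho-substituted, electron-rich ring may be slow, so that hydrodeiodination, non-carbonylative arylation or acylation of the enolate at oxygen could compete. The fallback sets out from 5 and 9 and comes back at 11, building the two bonds at C4 one after the other by classical acylation chemistry. Aryllithium 6, made from 5 as in step 3, would be quenched with CO2 and acidified with aq. NaH2PO4 to give 4,6-dimethoxy-2-(methoxymethoxy)-3-(3-methylbut-2-enyl)benzoic acid F1. Carbonyldiimidazole in THF would turn it into the acyl imidazole [4,6-dimethoxy-2-(methoxymethoxy)-3-(3-methylbut-2-enyl)phenyl](imidazol-1-yl)methanone F2. Ketone 9 would be deprotonated with LiN(SiMe3)2 (2.2 equiv, THF, −78 °C) to lithium (Z)-2-(methoxymethoxy)-1-[4-(methoxymethoxy)phenyl]ethenolate F3, and C-acylation of this enolate by F2 (crossed Claisen condensation, −78 → 0 °C) should give diketone 11.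

Step 7. Competing chelation of magnesium at the free 3-hydroxy-4-keto site may stall the demethylation at O5, and forcing the reaction could cost the O7 methyl ether or lead to hydroiodination or cyclisation at the prenyl chain. The fallback sets out from 13 and comes back at 14 by a protect, demethylate, deprotect sequence that leaves only one chelating site. Ac2O in pyridine would give 4-[3-acetoxy-5,7-dimethoxy-8-(3-methylbut-2-enyl)-4-oxochromen-2-yl]phenyl acetate F4. BCl3 in CH2Cl2 (−78 → 0 °C) should then cleave only the carbonyl-chelated O5 methyl ether to give 4-[3-acetoxy-5-hydroxy-7-methoxy-8-(3-methylbut-2-enyl)-4-oxochromen-2-yl]phenyl acetate F5, with no hydroxyl present to release HCl before work-up. K2CO3 in MeOH at rt would remove both acetates to give 14.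

Step 3. Deprotonation at the benzylic and allylic CH2 of the prenyl chain, or at the ring position between the two methoxy groups, may compete with metalation next to the acetal and give mixtures on iodination. The fallback sets out from 2 and comes back at 7, introducing iodine before the prenyl group and delivering the latter by a sigmatropic shift instead of a second lithiation.
- Aryllithium 4, made from 2 as in step 2, would be quenched with I2 to give 2-iodo-1,5-dimethoxy-3-(methoxymethoxy)benzene F6.
- Brief treatment with HCl in MeOH at rt would give 2-iodo-3,5-dimethoxyphenol F7.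
- O-alkylation with 3-chloro-3-methylbut-1-yne (DBU, CuCl2 cat., MeCN, 0 °C) would give 2-iodo-1,5-dimethoxy-3-[(2-methylbut-3-yn-2-yl)oxy]benzene F8.
- Semihydrogenation (H2, Pd/CaCO3 poisoned with Pb(OAc)2, quinoline, EtOAc) would give 2-iodo-1,5-dimethoxy-3-[(2-methylbut-3-en-2-yl)oxy]benzene F9.
- Aromatic Claisen rearrangement (PhNEt2, 130 °C) can only reach the one free ortho position and should give 2-iodo-3,5-dimethoxy-6-(3-methylbut-2-enyl)phenol F10.
- MOMCl and iPr2NEt in CH2Cl2 would then give 7.

**Further compounds**
F1 | step 5 | 4,6-dimethoxy-2-(methoxymethoxy)-3-(3-methylbut-2-enyl)benzoic acid | COc1cc(OC)c(C(=O)O)c(OCOC)c1CC=C(C)C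
F2 | step 5 | [4,6-dimethoxy-2-(methoxymethoxy)-3-(3-methylbut-2-enyl)phenyl](imidazol-1-yl)methanone | COc1cc(OC)c(C(=O)n2ccnc2)c(OCOC)c1CC=C(C)C
F3 | step 5 | lithium (Z)-2-(methoxymethoxy)-1-[4-(methoxymethoxy)phenyl]ethenolate | [Li+].[O-]/C(=C\OCOC)c1ccc(OCOC)cc1
F4 | step 7 | 4-[3-acetoxy-5,7-dimethoxy-8-(3-methylbut-2-enyl)-4-oxochromen-2-yl]phenyl acetate | COc1cc(OC)c2c(=O)c(OC(C)=O)c(-c3ccc(OC(C)=O)cc3)oc2c1CC=C(C)C
F5 | step 7 | 4-[3-acetoxy-5-hydroxy-7-methoxy-8-(3-methylbut-2-enyl)-4-oxochromen-2-yl]phenyl acetate | COc1cc(O)c2c(=O)c(OC(C)=O)c(-c3ccc(OC(C)=O)cc3)oc2c1CC=C(C)C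
F6 | step 3 | 2-iodo-1,5-dimethoxy-3-(methoxymethoxy)benzene | COCOc1cc(OC)cc(OC)c1I
F7 | step 3 | 2-iodo-3,5-dimethoxyphenol | COc1cc(O)c(I)c(OC)c1
F8 | step 3 | 2-iodo-1,5-dimethoxy-3-[(2-methylbut-3-yn-2-yl)oxy]benzene | COc1cc(OC)c(I)c(OC(C)(C)C#C)c1
F9 | step 3 | 2-iodo-1,5-dimethoxy-3-[(2-methylbut-3-en-2-yl)oxy]benzene | COc1cc(OC)c(I)c(OC(C)(C)C=C)c1
F10 | step 3 | 2-iodo-3,5-dimethoxy-6-(3-methylbut-2-enyl)phenol | COc1cc(OC)c(I)c(O)c1CC=C(C)C
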